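Compare two times: the time a flask has, and the time its substrate needs.

| flask | substrate | reagent | initiator | radical scavenger | remark | time |
|---|---|---|---|---|---|---|
| oak | 0.56 M | 0.84 M | 51 mM | 3.4 mM | the very flask that is asked about, followed so far |  |
| maple | 1.1 M | 0.84 M | 51 mM | 3.4 mM | run made earlier |  |
| flask | 0.56 M | 0.840 M | 51 mM | 3.4 mM |  | 30 min |

| run | time / min | product / % | substrate / % |
|---|---|---|---|
| oak | 1.00 | 1 | 102 |
| oak | 2.00 | 1 | 101 |
| oak | 5.00 | 0 | 98 |
| oak | 12.0 | 64 | 34 |
| maple | 1.00 | 0 | 103 |
| maple | 2.00 | 0 | 99 |
| maple | 5.00 | 1 | 101 |
| maple | 12.0 | 37 | 68 |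

(each reading ± 1.5 percentage points)

1. concentration of product at 30 min, in M
2. concentration of reagent at 30 min, in M



Read the dead time, the induction period, first. Oak still shows 0% product at 5.00 min. Then take the average rate r from there to 12.0 min: oak gives 0.0512 M/min. Maple, with about twice the substrate, gives 0.0581 M/min. So treat r as roughly independent of substrate.

Now divide oak's charge by r. At that rate the substrate needs about 10.9 min, and oak has 25.0 min after the dead time. Call available time over needed time the run-out ratio ρ: here 2.29. Oak has more time than it needs. Reagent, at 0.840 M, is charged above substrate at 0.56 M, so with one reagent per substrate, substrate is the limiting reagent. Expect product near that charge.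

The forecast gives 0.55 M product and 0.29 M reagent: “conversion should be essentially complete”.

The flask gives 0.550 M product and 0.290 M reagent.

    initiator → 2 initiating radical (k = 9.60 × 10⁻⁵ /s)
    substrate + initiating radical → capped initiator + first chain carrier (k = 2.50 × 10⁵ /M/s)
    reagent + first chain carrier ⇌ product + second chain carrier (K = 1.60, k = 4300 /M/s)
    substrate + second chain carrier → released group + first chain carrier (k = 35000 /M/s)
    2 first chain carrier → ended chains A (k = 3.00 × 10⁷ /M/s)
    second chain carrier + radical scavenger → ended chains B (k = 1.50 × 10⁸ /M/s)

With ρ at 2.29, the flask holds 14.6% of its substrate at 15.0 min and 0% at 30.0 min. Now take the same recipe read at 8.0 min: ρ is 0.274, which predicts 0.154 M product. That neighbour holds 0.165 M. Back in the asked flask, ten times the time leaves product at 0.550 M and reagent at 0.290 M. Initiator still moves, from 84% of its charge at 30.0 min to 17.8% at 300 min.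

The runs come from a simulation with made-up constants; scatter was added.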